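**Retrosynthetic overview**
- Feature: ring A is a 1,3,5-trisubstituted benzene (C1 OH, C3 chain, C5 O-ring B). Its C3-C4-C5-C6 edge has the substituent pattern of C6-C5-C4-C3 of a 6-alkyl-4-aryloxy-2-pyrone, so ring A is carried through the synthesis as a pyrone.
- Last C-C disconnection: ring A C2-C3 and C1-C6. This leads back to a macrocyclic 3-carbomethoxy-2-pyrone plus a ketene acetal, joined by (4+2) addition with loss of CO2 and MeOH. The C6 ester is then removed and the three methyl ethers are cleaved.
- Macrocycle: opened in the middle of the C16 chain (ring-closing metathesis, then saturation). This places the ring closure away from the hindered ether.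
- Ether C5-O: ring B C1 phenol plus a 4-chloropyrone, by addition-elimination activated by the C3 ester. The phenol comes from 1-bromo-3,5-dimethoxybenzene, and the pyrone from a gamma-alkylated dioxinone and dimethyl malonate.
- Ring order: ring B (bought), pyrone ring, 22-membered ring, ring A.

Key step: step 10

Assumption: the target is treated as achiral (no stereocentre, ansa chain long enough for free rotation), and the omega-iodoalkene and the ketene acetal are taken as catalogue chemicals.

**Step 1**
Reactants: 1 1-bromo-3,5-dimethoxybenzene; 2 11-bromoundec-1-ene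
Product: 4 1,3-dimethoxy-5-(undec-10-en-1-yl)benzene, via undec-10-en-1-ylmagnesium bromide 3 (not isolated)
Conditions: 2, Mg, THF, 40 °C; then 1, PdCl2(dppf) (2 mol %), THF, 65 °C
Reagents that add atoms: none
Why: Kumada-Corriu cross-coupling of a primary alkylmagnesium bromide with an aryl bromide is reliable under PdCl2(dppf), whose wide bite angle favours reductive elimination over beta-hydride elimination, and the remote terminal alkene is a spectator.

**Step 2**
Reactants: 4 1,3-dimethoxy-5-(undec-10-en-1-yl)benzene
Product: 6 2,4-dimethoxy-6-(undec-10-en-1-yl)benzaldehyde, via aryl iminium chloride 5 (not isolated)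
Conditions: POCl3, DMF, 0 to 70 °C; then H2O
Reagents that add atoms: DMF, CN(C)C=O; water, O
Why: Vilsmeier-Haack formylation of 5-alkylresorcinol dimethyl ethers is known to occur para to one methoxy group and ortho to the other, next to the chain, rather than at the crowded carbon between the two methoxy groups, so the formyl group marks the future ring B C1, and an unactivated alkene is not attacked by the chloroiminium ion.

**Step 3**
Reactants: 6 2,4-dimethoxy-6-(undec-10-en-1-yl)benzaldehyde
Product: 8 2,4-dimethoxy-6-(undec-10-en-1-yl)phenol, via aryl formate 7 (not isolated)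
Conditions: 30% aq H2O2, H2SO4 (cat.), MeOH, 0 °C to rt
Reagents that add atoms: hydrogen peroxide, OO
Why: Acid-catalysed Dakin-type oxidation: hydrogen peroxide adds to the aldehyde, the very electron-rich aryl group migrates to oxygen, and formate 7 is methanolysed in the same pot, while the absence of a peracid leaves the terminal alkene untouched.

**Step 4**
Reactants: 9 2,2,6-trimethyl-4H-1,3-dioxin-4-one; 10 6-iodohex-1-ene
Product: 12 6-(hept-6-en-1-yl)-2,2-dimethyl-4H-1,3-dioxin-4-one, via lithium dienolate 11 (not isolated)
Conditions: 9, LiN(iPr)2, THF, -78 °C; then 10, DMPU, -78 to 0 °C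
Reagents that add atoms: none
Why: Vinylogous enolate alkylation: the cross-conjugated lithium dienolate 11 is known to be alkylated at its exocyclic gamma-carbon by primary omega-alkenyl iodides in the presence of a dipolar cosolvent, which turns the C6 methyl group into the first CH2 of the chain.

**Step 5**
Reactants: 12 6-(hept-6-en-1-yl)-2,2-dimethyl-4H-1,3-dioxin-4-one; 13 dimethyl malonate
Product: 17 methyl 6-(hept-6-en-1-yl)-4-hydroxy-2-oxo-2H-pyran-3-carboxylate, via sodium dimethyl malonate 14 (not isolated), via acylketene 15 (not isolated), via acyclic acylmalonate 16 (not isolated)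
Conditions: 13, NaH, THF, 0 °C; then 12, toluene, 110 °C (THF and acetone distilled off); then 1 M HCl
Reagents that add atoms: none
Why: Thermal retro-(4+2) cleavage of the dioxinone releases acetone and acylketene 15, which C-acylates the malonate enolate in the way known for diketene and its acetone adduct, and the enol oxygen of the C6 ketone in 16 then closes the pyrone ring by 6-exo-trig attack on one ester with loss of methanol, the process being driven by formation of the strongly acidic 4-hydroxy-2-pyrone as its sodium salt.

**Step 6**
Reactants: 17 methyl 6-(hept-6-en-1-yl)-4-hydroxy-2-oxo-2H-pyran-3-carboxylate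
Product: 18 methyl 4-chloro-6-(hept-6-en-1-yl)-2-oxo-2H-pyran-3-carboxylate
Conditions: (COCl)2, DMF (cat.), CH2Cl2, 0 °C to rt
Reagents that add atoms: oxalyl chloride, O=C(Cl)C(=O)Cl
Why: Conversion of a vinylogous acid into a vinylogous acid chloride: the chloroiminium salt from oxalyl chloride and DMF activates the acidic C4 hydroxyl and chloride replaces it by addition-elimination, as known for cyclic 1,3-dicarbonyl compounds and 4-hydroxy-2-pyrones, while ester, lactone and alkene are inert.

**Step 7**
Reactants: 8 2,4-dimethoxy-6-(undec-10-en-1-yl)phenol; 18 methyl 4-chloro-6-(hept-6-en-1-yl)-2-oxo-2H-pyran-3-carboxylate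
Product: 19 methyl 4-[2,4-dimethoxy-6-(undec-10-en-1-yl)phenoxy]-6-(hept-6-en-1-yl)-2-oxo-2H-pyran-3-carboxylate
Conditions: Cs2CO3, MeCN, 0 °C to rt
Reagents that add atoms: none
Why: Addition-elimination at a vinylic carbon (vinylogous acyl substitution): C4 of 18 is the chloride-bearing beta-carbon of an alkylidene malonate, so even the di-ortho-substituted phenoxide of 8 should add and expel chloride at or below room temperature, as 4-halo-2-pyrones do with phenols.

**Step 8**
Reactants: 19 methyl 4-[2,4-dimethoxy-6-(undec-10-en-1-yl)phenoxy]-6-(hept-6-en-1-yl)-2-oxo-2H-pyran-3-carboxylate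
Product: 20 unsaturated macrocyclic pyrone (ring B C6-(CH2)9-CH=CH-(CH2)5-pyrone C6; E/Z mixture expected)
Conditions: second-generation Grubbs catalyst RuCl2(=CHPh)(PCy3)(SIMes) (5 mol %), CH2Cl2 (1 mM), 40 °C
Reagents that add atoms: none
Why: Ring-closing metathesis of two unhindered terminal alkenes at high dilution is driven by loss of ethene and closes large unstrained rings in long alkyl chains reliably, the electron-poor tri- and tetrasubstituted pyrone double bonds do not engage the ruthenium alkylidene, and the alkene geometry is left uncontrolled because step 9 erases it.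

**Step 9**
Reactants: 20 unsaturated macrocyclic pyrone
Product: 21 saturated macrocyclic pyrone (methyl 4-aryloxy-6-alkyl-2-oxo-2H-pyran-3-carboxylate; pyrone C6 and ring B C6 joined by (CH2)16)
Conditions: H2 (1 atm), RhCl(PPh3)3 (10 mol %), toluene, 40 °C
Reagents that add atoms: none
Why: Homogeneous hydrogenation with RhCl(PPh3)3 discriminates by degree of substitution, so the 1,2-disubstituted chain alkene (both geometric isomers converge) is reduced while the trisubstituted C5=C6 and tetrasubstituted C3=C4 bonds of the pyrone stay intact.

**Step 10**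
Reactants: 21 saturated macrocyclic pyrone; 22 1,1-dimethoxyethene
Product: 25 tri-O-methylgrevirobstol B carrying CO2Me at ring A C6, via bridged lactone 23 (not isolated), via cyclohexadiene acetal 24 (not isolated)
Conditions: 22 (10 equiv), mesitylene, sealed tube, 140 °C
Reagents that add atoms: none
Why: The polarised ketene acetal 22 and the electron-poor diene of 21 (C3=C4-C5=C6, lowered in energy by the C3 ester and the lactone carbonyl) combine in an asynchronous, suprafacial inverse-electron-demand Diels-Alder reaction in which the CH2 terminus bonds ahead to pyrone C6 and the acetal carbon follows onto C3, giving the 2-oxabicyclo[2.2.2]octenone 23. At the reaction temperature 23 expels CO2 by retro-(4+2) cleavage to the cyclohexadiene acetal 24, and 1,2-elimination of methanol aromatises it to 25. The closest known reaction type is the benzannulation of 3-carbomethoxy-2-pyrones, 6-alkyl-substituted ones included, with 1,1-dialkoxyethenes to 2-alkoxybenzoates; the C4 aryloxy donor makes the present diene less reactive, which is answered by excess 22 and a higher temperature. Ring A is closed as a six-membered carbocycle by intermolecular (4+2) cycloaddition (bonds C2-C3 and C1-C6), while the 22-membered ring keeps its size because pyrone C6-C5-C4 and arene C3-C4-C5 are the same three atoms of its perimeter. The two bridgehead stereocentres of 23 arise as a racemate with a relative configuration dictated by the bicycle and are erased on aromatisation, so nothing has to be controlled. The step needs regioselectivity (oxygen at C1, meta to chain and ether) and site selectivity (C6 rather than C4, since addition at C4 could expel the aryloxide): the first is secured by the C3 ester, which makes C6 the electrophilic diene terminus and C3 the carbon that closes onto the dialkoxycarbenium end, and the second by the oxygen lone pair and the two ortho substituents of ring B, which deactivate and shield C4, and by the fact that only attack at C6 can collapse to a cycloadduct.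

**Step 11**
Reactants: 25 tri-O-methylgrevirobstol B carrying CO2Me at ring A C6
Product: 26 tri-O-methylgrevirobstol B 6-carboxylic acid
Conditions: KOH, DMSO-H2O, 100 °C; then 1 M HCl
Reagents that add atoms: potassium hydroxide, [K+].[OH-]
Why: Ester saponification by acyl-oxygen cleavage, run with poorly solvated hydroxide in aqueous DMSO because the ester is flanked by two ortho oxygen substituents, leaves the methyl ethers and the diaryl ether untouched.

**Step 12**
Reactants: 26 tri-O-methylgrevirobstol B 6-carboxylic acid
Product: 27 tri-O-methylgrevirobstol B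
Conditions: Ag2CO3 (10 mol %), AcOH (5 mol %), DMSO, 120 °C
Reagents that add atoms: none
Why: Silver-catalysed protodecarboxylation is known for ortho,ortho'-dioxygenated benzoic acids, whose two ortho oxygens twist the carboxylate out of the ring plane and stabilise the arylsilver species that is then protonated, and no acylation side path exists because both ring B positions next to the ether oxygen are substituted.

**Step 13**
Reactants: 27 tri-O-methylgrevirobstol B
Product: 29 grevirobstol B, via tris(dibromoboryl) ether 28 (not isolated)
Conditions: BBr3 (6 equiv), CH2Cl2, -78 °C to rt; then H2O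
Reagents that add atoms: none
Why: Lewis-acid ether cleavage: BBr3 binds each methoxy oxygen and bromide removes the methyl group by SN2, the diaryl ether offers no sp3 carbon and survives, and hydrolysis of the aryl borates 28 frees the three phenols.

**Compound list**
1 | 1-bromo-3,5-dimethoxybenzene | COc1cc(Br)cc(OC)c1 | starting material
2 | 11-bromoundec-1-ene | C=CCCCCCCCCCBr | starting material
3 | undec-10-en-1-ylmagnesium bromide (not isolated) | C=CCCCCCCCCC[Mg]Br | intermediate
4 | 1,3-dimethoxy-5-(undec-10-en-1-yl)benzene | COc1cc(CCCCCCCCCC=C)cc(OC)c1 | intermediate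
5 | N-[2,4-dimethoxy-6-(undec-10-en-1-yl)benzylidene]-N-methylmethanaminium chloride (not isolated) | C[N+](C)=Cc1c(OC)cc(OC)cc1CCCCCCCCCC=C.[Cl-] | intermediate
6 | 2,4-dimethoxy-6-(undec-10-en-1-yl)benzaldehyde | O=Cc1c(OC)cc(OC)cc1CCCCCCCCCC=C | intermediate
7 | 2,4-dimethoxy-6-(undec-10-en-1-yl)phenyl formate (not isolated) | O=COc1c(OC)cc(OC)cc1CCCCCCCCCC=C | intermediate
8 | 2,4-dimethoxy-6-(undec-10-en-1-yl)phenol (ring B; OH at C1) | Oc1c(OC)cc(OC)cc1CCCCCCCCCC=C | intermediate
9 | 2,2,6-trimethyl-4H-1,3-dioxin-4-one | CC1=CC(=O)OC(C)(C)O1 | starting material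
10 | 6-iodohex-1-ene | C=CCCCCI | starting material
11 | lithium 2,2-dimethyl-6-methylidene-6H-1,3-dioxin-4-olate (not isolated) | [Li+].[O-]C1=CC(=C)OC(C)(C)O1 | intermediate
12 | 6-(hept-6-en-1-yl)-2,2-dimethyl-4H-1,3-dioxin-4-one | C=CCCCCCC1=CC(=O)OC(C)(C)O1 | intermediate
13 | dimethyl malonate | COC(=O)CC(=O)OC | starting material
14 | sodium dimethyl malonate (not isolated) | [Na+].COC(=O)[CH-]C(=O)OC | intermediate
15 | 3-oxodeca-1,9-dien-1-one, the acylketene (not isolated) | C=CCCCCCC(=O)C=C=O | intermediate
16 | dimethyl 2-(3-oxodec-9-enoyl)propanedioate (not isolated) | C=CCCCCCC(=O)CC(=O)C(C(=O)OC)C(=O)OC | intermediate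
17 | methyl 6-(hept-6-en-1-yl)-4-hydroxy-2-oxo-2H-pyran-3-carboxylate | C=CCCCCCC1=CC(O)=C(C(=O)OC)C(=O)O1 | intermediate
18 | methyl 4-chloro-6-(hept-6-en-1-yl)-2-oxo-2H-pyran-3-carboxylate | C=CCCCCCC1=CC(Cl)=C(C(=O)OC)C(=O)O1 | intermediate
19 | methyl 4-[2,4-dimethoxy-6-(undec-10-en-1-yl)phenoxy]-6-(hept-6-en-1-yl)-2-oxo-2H-pyran-3-carboxylate | C=CCCCCCC1=CC(Oc2c(OC)cc(OC)cc2CCCCCCCCCC=C)=C(C(=O)OC)C(=O)O1 | intermediate
20 | unsaturated macrocyclic pyrone: 3-carbomethoxy-2-pyrone with C4-O-ring B C1 and with C6 joined to ring B C6 by (CH2)5-CH=CH-(CH2)9; 22-membered ring; E/Z mixture expected, E isomer drawn | O=C1OC2=CC(=C1C(=O)OC)Oc1c(OC)cc(OC)cc1CCCCCCCCC/C=C/CCCCC2 | intermediate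
21 | saturated macrocyclic pyrone: methyl 4-aryloxy-6-alkyl-2-oxo-2H-pyran-3-carboxylate with pyrone C6 and ring B C6 joined by (CH2)16 | O=C1OC2=CC(=C1C(=O)OC)Oc1c(OC)cc(OC)cc1CCCCCCCCCCCCCCCC2 | intermediate
22 | 1,1-dimethoxyethene | C=C(OC)OC | starting material
23 | bridged lactone: 2-oxabicyclo[2.2.2]oct-5-en-3-one cycloadduct, bridgeheads at former pyrone C6 and C3; racemic, one enantiomer drawn (not isolated) | O=C1O[C@@]23CC(OC)(OC)[C@]1(C(=O)OC)C(=C2)Oc1c(OC)cc(OC)cc1CCCCCCCCCCCCCCCC3 | intermediate
24 | cyclohexa-1,3-diene dimethyl acetal formed by loss of CO2 from 23 (not isolated) | COC1(OC)CC2=CC(=C1C(=O)OC)Oc1c(OC)cc(OC)cc1CCCCCCCCCCCCCCCC2 | intermediate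
25 | tri-O-methylgrevirobstol B carrying a methyl ester at ring A C6 | COc1cc2cc(c1C(=O)OC)Oc1c(OC)cc(OC)cc1CCCCCCCCCCCCCCCC2 | intermediate
26 | tri-O-methylgrevirobstol B 6-carboxylic acid | COc1cc2cc(c1C(=O)O)Oc1c(OC)cc(OC)cc1CCCCCCCCCCCCCCCC2 | intermediate
27 | tri-O-methylgrevirobstol B | COc1cc2cc(c1)Oc1c(OC)cc(OC)cc1CCCCCCCCCCCCCCCC2 | intermediate
28 | tris(dibromoboryl) ether of grevirobstol B, idealised (not isolated) | BrB(Br)Oc1cc2cc(c1)Oc1c(OB(Br)Br)cc(OB(Br)Br)cc1CCCCCCCCCCCCCCCC2 | intermediate
29 | grevirobstol B | Oc1cc2cc(c1)Oc1c(O)cc(O)cc1CCCCCCCCCCCCCCCC2 | target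

**Step count**
- Total: 13 steps.
- Longest linear sequence: 10 steps (steps 1-3 then 7-13; the branch of steps 4-6 then 7-13 is equally long).

**Steps most likely to fail**

1. Step 10 (key step).
   - What may go wrong: the C4 aryloxy and C6 alkyl donors may slow the cycloaddition. Thermal oligomerisation of the ketene acetal could then take over. So could its conjugate addition at C4 followed by expulsion of the aryloxide, which opens the macrocycle.
   - Fallback: ring A is brought in as a finished arene and the ether is made by copper catalysis. The fallback sets out from phenol 8 and returns at 27. 3,5-Dibromoanisole (in excess) is coupled once with hept-6-en-1-ylmagnesium bromide under PdCl2(dppf) to give 1-bromo-3-(hept-6-en-1-yl)-5-methoxybenzene F1. Ullmann-type coupling of F1 with 8 (CuI, picolinic acid, K3PO4, DMSO, 90 °C, a system known to accept di-ortho-substituted phenols) gives the open diaryl ether diene F2. Ring-closing metathesis as in step 8 gives the macrocyclic diaryl ether alkene F3. Hydrogenation over Pd/C then gives 27.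

2. Step 5.
   - What may go wrong: the thermally released acylketene may dimerise or be intercepted on oxygen faster than the sparingly soluble malonate enolate acylates on carbon. Lactonisation of the acyclic adduct may also stall.
   - Fallback: the pyrone is built first and the chain is attached afterwards. The fallback sets out from 13 and 10 and returns at 17. Sodium dimethyl malonate from 13 is acetoacetylated with diketene (THF, 0 °C to rt, then acid), the classical form of this ring synthesis, to give methyl 4-hydroxy-6-methyl-2-oxo-2H-pyran-3-carboxylate F4. Double deprotonation of F4 (LiN(iPr)2, 2.2 equiv, THF-DMPU, -78 °C) and alkylation of the C6 methyl carbanion with 10 then gives 17. This alkylation is known for dianions of 4-hydroxy-6-methyl-2-pyrones.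

3. Step 9.
   - What may go wrong: reduction of the E alkene may be sluggish, or hydrogen may creep onto the pyrone C5=C6 bond under forcing.
   - Fallback: the order of events is changed so that the alkene is saturated only when no pyrone is left. The fallback sets out from 20 and returns at 25. Compound 20 is heated with 22 as in step 10 (an isolated disubstituted alkene does not react with a ketene acetal) to give the unsaturated macrocyclic benzoate F5. Hydrogenation over Pd/C in EtOAc then gives 25.

**Further compounds**
F1 | step 10 | 1-bromo-3-(hept-6-en-1-yl)-5-methoxybenzene | COc1cc(Br)cc(CCCCCC=C)c1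
F2 | step 10 | open diaryl ether diene, 1-[3-(hept-6-en-1-yl)-5-methoxyphenoxy]-2,4-dimethoxy-6-(undec-10-en-1-yl)benzene | COc1cc(CCCCCC=C)cc(Oc2c(OC)cc(OC)cc2CCCCCCCCCC=C)c1
F3 | step 10 | macrocyclic diaryl ether alkene (didehydro tri-O-methylgrevirobstol B; E/Z mixture expected, E isomer drawn) | COc1cc2cc(c1)Oc1c(OC)cc(OC)cc1CCCCCCCCC/C=C/CCCCC2
F4 | step 5 | methyl 4-hydroxy-6-methyl-2-oxo-2H-pyran-3-carboxylate | CC1=CC(O)=C(C(=O)OC)C(=O)O1
F5 | step 9 | unsaturated macrocyclic benzoate (chain alkene analogue of 25; E/Z mixture expected, E isomer drawn) | COc1cc2cc(c1C(=O)OC)Oc1c(OC)cc(OC)cc1CCCCCCCCC/C=C/CCCCC2
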